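Numbering: C1 tertiary carbinol; C2(=O)-C3=C4-C15 the (Z)-butenoyl chain; C5 isovalerate carbon; C6 lactone O-carbon; C7 ring-fusion carbon; C8 CH2; C9 CHOH; C10 CHMe; C11-C13 methylene-lactone carbons. α is the ring face bearing the C6 oxygen and β the other face, so the target is 5β-O, 6α-O, 7α-C11, 9β-OH, 10α-Me, 1α-OH, 1β-acyl (1S,5S,6R,7S,9R,10S). NAP = naphthalen-2-ylmethyl, TES = triethylsilyl.
Enabling feature: in the cycloheptane ring, C6 and C9 both carry oxygen and stand 1,4 to each other. The three carbons joining them on the short side, C5(O)-C1(O)-C10, form an oxygenated C3 unit. The ring is therefore furan (C6-C7-C8-C9 plus one bridging O) joined to a 1-alkoxy-2-oxyallyl cation (C5-C1-C10).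
Retrosynthetic cuts, in order: C5-O acyl; the C12 lactone carbonyl back to an isopropenyl CH3; C2-C3; C9-O (held as a C2 γ-lactone); C7-C11 with return of the C9-O bridge bond; C1-OH and C10-CH3; C1-C2; last, C5-C6 and C9-C10 together.
Forward order: the furan ring comes first and step 3 closes the cycloheptene across it. The bridge is opened at C9 when C7-C11 forms. A temporary C2/C9 γ-lactone is then closed and later opened by C3, and the methylene lactone closes in the last step.
Stereochemistry: C5 and C6 (and a sacrificial C9) come from the catalyst-controlled cycloaddition. C10, C1 and C7 come from attack on the exo (α) face of the rigid bicycle, and C9 from anti iodolactonisation by the β-carboxyl. The Z alkene comes from (Z)-1-bromopropene and is kept as an allylic silyl ether until the final oxidation.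
Tactics: NAP replaces benzyl so that C5-O can be freed with DDQ beside three C=C bonds. C2 enters as CO on a C1 enol triflate, so C10-Me and C1-OH arise by conjugate addition and ketene-acetal oxidation; this avoids an epimerisable axial α-methyl ketone and any osmylation beside the strained C7=C8 bond.

Key step: step 3

Remark 1: the squaramide antipode that leads to (1R,2S,5R)-7 is used; which antipode this is has to be fixed by a first run.
Remark 2: the C2 carbinol (or lactol) carbon in 22, 25-27 and 29-32 forms as an epimer mixture and is drawn without descriptor, because the last step makes it trigonal.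

Step 1
Reactants: 1 methylglyoxal 1,1-dimethyl acetal; 2 naphthalen-2-ylmethanol (2.2 equiv)
Product: 3 1,1-bis(naphthalen-2-ylmethoxy)propan-2-one
Conditions: p-TsOH·H2O (2 mol%), cyclohexane, reflux, MeOH removed over 4 Å molecular sieves
Reagents that add atoms: none
Why: Acid-catalysed transacetalisation driven by removal of methanol; the NAP group should behave like benzyl in step 3 yet is cleavable later by DDQ.

Step 2
Reactants: 3 1,1-bis(naphthalen-2-ylmethoxy)propan-2-one
Product: 4 3,3-bis(naphthalen-2-ylmethoxy)-2-(triethylsilyloxy)prop-1-ene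
Conditions: LiN(i-Pr)2 (LDA), THF, −78 °C; Et3SiCl, −78 → 0 °C
Reagents that add atoms: chlorotriethylsilane, CC[Si](CC)(CC)Cl
Why: Kinetic enolate formation at the methyl group (the acetal CH is hindered and electronically deactivated) followed by O-silylation is a standard silyl enol ether synthesis.

Step 3
Reactants: 4 3,3-bis(naphthalen-2-ylmethoxy)-2-(triethylsilyloxy)prop-1-ene; 5 furan (5 equiv)
Product: 7 (1R,2S,5R)-2-(naphthalen-2-ylmethoxy)-8-oxabicyclo[3.2.1]oct-6-en-3-one (ether equatorial; anti to the bridge), via silyloxyallyl cation 6 (not isolated)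
Conditions: Et3SiOTf (20 mol%), chiral tert-leucine arylpyrrolidine squaramide (20 mol%), Et2O, −78 °C
Reagents that add atoms: none
Why: Et3SiOTf, made more Lewis acidic by triflate binding to the squaramide, removes one NAP-oxy group from 4 and leaves cation 6 as a chiral ion pair; furan then bonds through its two α-carbons to both allyl termini (C5-C6 at the oxocarbenium end, C9-C10 at the enol silane end), and loss of Et3Si+ to triflate regenerates the promoter. The closest known reaction type is the (4+3) cycloaddition of 1-alkoxy-2-silyloxyallyl cations from 2-silyloxyacrolein acetals with furan, including its enantioselective anion-binding version with dibenzyl acetals. One ring is closed, the cycloheptene C5-C6-C7-C8-C9-C10-C1, by a suprafacial 4π+2π union across the furan, so the furan oxygen ends as a one-atom bridge between C6 and C9. C6 and C9 are tied to each other by that bridge, C5 is set relative to them by the compact approach of the W-shaped cation (alkoxy group equatorial, anti to the bridge), and the absolute sense comes from the cation face left open by the bound catalyst. The step needs enantioface control and compact-versus-extended control only, since the symmetry of furan removes any regiochemical choice, and excess furan at −78 °C should suppress Friedel-Crafts-type interception after the first bond.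

Step 4
Reactants: 7 cycloadduct ketone
Product: 8 C1(C10)-enol triflate of 7 (C1(OTf)=C10H; 5β-ONAP; 6α,9α-oxygen bridge; C7=C8)
Conditions: LiN(i-Pr)2 (LDA), THF, −78 °C; PhNTf2, −78 → 0 °C; then H2O
Reagents that add atoms: N-phenylbis(trifluoromethanesulfonimide), O=S(=O)(N(c1ccccc1)S(=O)(=O)C(F)(F)F)C(F)(F)F
Why: Kinetic deprotonation should take the exo-axial proton of the C10 methylene rather than the proton on alkoxy-bearing C5, and O-triflation of the enolate (enol triflate synthesis) fixes C1=C10 without touching C5, C6 or C9.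

Step 5
Reactants: 8 enol triflate
Product: 9 methyl C1-carboxylate (C2O2Me on C1; C1=C10H; 5β-ONAP; 6α,9α-oxygen bridge; C7=C8)
Conditions: Pd(OAc)2 (5 mol%), dppf (6 mol%), CO (1 atm), MeOH, Et3N, DMF, 50 °C
Reagents that add atoms: carbon monoxide, [C-]#[O+]; methanol, CO
Why: Palladium-catalysed alkoxycarbonylation of an enol triflate (oxidative addition to zerovalent palladium, CO insertion, methanolysis) forms C1-C2 at the acid oxidation level and creates no stereocentre.

Step 6
Reactants: 9 unsaturated methyl ester
Product: 12 methyl ester bearing axial 10α-methyl; equatorial 1α-OH; axial 1β-CO2Me (bridge; 5β-ONAP; C7=C8 unchanged), via silyl ketene acetal 10 (not isolated), via O-trimethylsilyl hydroxy ester 11 (not isolated)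
Conditions: Me2CuLi (from MeLi, CuI), Me3SiCl, THF-Et2O, −78 → −30 °C; pentane extraction; dimethyldioxirane, acetone-CH2Cl2, −78 °C; 1 M HCl, THF, 0 °C
Reagents that add atoms: lithium dimethylcuprate, [Li+].C[Cu-]C; chlorotrimethylsilane, C[Si](C)(C)Cl; dimethyldioxirane, CC1(C)OO1
Why: Silyl-chloride-accelerated cuprate conjugate addition attacks C10 from the exo face (the endo face lies under the C7=C8 bridge) and sets the axial 10α-methyl, and Rubottom-type oxidation of the electron-rich ketene acetal from the same face sets 1α-OH well before the electron-poor C7=C8 bond can react.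

Step 7
Reactants: 12 hydroxy ester
Product: 13 bicyclic 1,2-diol (1α-OH; 1β-CH2OH; 10α-Me; 5β-ONAP; 6α,9α-oxygen bridge; C7=C8)
Conditions: LiAlH4, THF, 0 °C
Reagents that add atoms: none
Why: Hydride reduction of the ester takes C2 to the alcohol level, so the organolithium of the next step meets no carbonyl group and no stereocentre is affected.

Step 8
Reactants: 13 bicyclic diol; 14 2-bromopropene
Product: 16 cyclohept-8-ene triol (6α-OH; 7α-isopropenyl; C8=C9; 10α-Me; 1α-OH; 1β-CH2OH; 5β-ONAP), via isopropenyllithium 15 (not isolated)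
Conditions: 14, Li (1% Na), Et2O, 0 °C (6 equiv of 15); then 13, Et2O-pentane, 0 °C → rt; then H2O
Reagents that add atoms: none
Why: Syn SN2′ ring opening of an 8-oxabicyclo[3.2.1]octene by an organolithium, in which lithium bound to the bridge oxygen delivers carbon to the exo face so that C11 ends cis to the C6 oxygen, with attack at C7 rather than C8 expected because C9-O is the weaker bridge bond (antiperiplanar to the donor C10-H bond, whereas C6-O is antiperiplanar to and inductively strengthened by the C5-O bond).

Step 9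
Reactants: 16 triol
Product: 18 α-hydroxy acid (C2O2H on the β face of C1; otherwise as 16), via hydroxy aldehyde 17 (not isolated)
Conditions: TEMPO (20 mol%), PhI(OAc)2 (2.2 equiv), MeCN-pH 7 buffer, 0 °C → rt
Reagents that add atoms: water, O
Why: Nitroxyl-catalysed oxidation selects the primary carbinol over the hindered secondary C6-OH and the tertiary C1-OH and runs through the aldehyde hydrate to the acid without touching the two alkenes.

Step 10
Reactants: 18 hydroxy acid
Product: 19 iodolactone (C2(=O)-O-C9 γ-lactone on the β face; 8α-iodide; 6α-OH; 7α-isopropenyl; 10α-Me; 1α-OH; 5β-ONAP)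
Conditions: I2, NaHCO3, MeCN, 0 °C, dark
Reagents that add atoms: iodine, [I][I]
Why: Iodolactonisation of a γ,δ-unsaturated acid (5-exo, anti addition) lets the β-carboxylate reach only the β face of C9 while iodine takes the α face of C8, which sets the 9β-oxygen; iodonium formation at the isopropenyl group is reversible and has no five-membered outlet.

Step 11
Reactants: 19 iodolactone
Product: 20 lactone with C8 as CH2 (otherwise as 19)
Conditions: Bu3SnH, AIBN (10 mol%), toluene, 80 °C
Reagents that add atoms: none
Why: Radical-chain dehalogenation removes iodine from C8, whose radical has no favourable cyclisation mode onto the isopropenyl group, and avoids the reductive elimination that zinc would cause.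

Step 12
Reactants: 20 lactone
Product: 21 allylic alcohol (7α-C(=CH2)CH2OH; 6α-OH; C2/C9 lactone; 1α-OH; 10α-Me; 5β-ONAP)
Conditions: SeO2 (30 mol%), t-BuOOH (3 equiv), CH2Cl2, 0 °C → rt
Reagents that add atoms: tert-butyl hydroperoxide, CC(C)(C)OO
Why: Selenium-dioxide-catalysed allylic hydroxylation (ene reaction then [2,3] shift) acts on the only alkene present and prefers the methyl group over the hindered C7 methine, as is usual for ring-bound isopropenyl groups.

Step 13
Reactants: 21 allylic alcohol lactone
Product: 22 bridged lactol (C2H(OH)-O-C9; otherwise as 21)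
Conditions: i-Bu2AlH (5 equiv), CH2Cl2, −78 °C
Reagents that add atoms: none
Why: Partial reduction of a γ-lactone by i-Bu2AlH stops at the aluminium lactolate at −78 °C, and the three free hydroxyls only consume extra hydride.

Step 14
Reactants: 22 lactol; 23 (Z)-1-bromoprop-1-ene
Product: 25 pentaol (1α-OH; C2H(OH)-(Z)-CH=CH-CH3 on the β face of C1; 9β-OH; 6α-OH; 7α-C(=CH2)CH2OH; 10α-Me; 5β-ONAP), via (Z)-prop-1-enyllithium 24 (not isolated)
Conditions: 23, t-BuLi (2 equiv per 23), Et2O, −78 °C (7 equiv of 24); then 22, THF, −78 → 0 °C; then H2O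
Reagents that add atoms: none
Why: Halogen-lithium exchange and 1,2-addition of the alkenyllithium to the open hydroxy-aldehyde form of the lactol both retain alkene geometry, so C2-C3 forms with the Z double bond in place and 9β-OH is released.

Step 15
Reactants: 25 pentaol
Product: 26 tetrakis(triethylsilyl) ether (OTES at C2, C6, C9 and C12; 1α-OH free; 5β-ONAP)
Conditions: Et3SiOTf (4.4 equiv), 2,6-lutidine, CH2Cl2, −78 °C
Reagents that add atoms: triethylsilyl trifluoromethanesulfonate, CC[Si](CC)(CC)OS(=O)(=O)C(F)(F)F
Why: Silyl triflate etherification covers the primary and the three secondary hydroxyls at low temperature, while the tertiary C1-OH, flanked by three branched carbons, should stay free.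

Step 16
Reactants: 26 tetrakis-TES ether
Product: 27 C5 alcohol (5β-OH; otherwise as 26)
Conditions: DDQ, CH2Cl2-pH 7 buffer (10:1), 0 °C → rt
Reagents that add atoms: none
Why: Oxidative cleavage of a naphthylmethyl ether by DDQ (hydride abstraction, then hydrolysis of the oxocarbenium ion) spares isolated alkenes and silyl ethers, and the water present prevents capture by C1-OH as an arylidene acetal.

Step 17
Reactants: 27 C5 alcohol; 28 3-methylbutanoic (isovaleric) anhydride
Product: 29 5β-isovalerate (OTES at C2, C6, C9, C12; 1α-OH free)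
Conditions: DMAP, Et3N, CH2Cl2, rt
Reagents that add atoms: none
Why: DMAP-catalysed acyl transfer reaches the only free secondary hydroxyl, the tertiary C1-OH is inert under these conditions, and no enone is yet present that the nucleophilic catalyst could isomerise.

Step 18
Reactants: 29 silylated isovalerate
Product: 30 pentaol isovalerate (free OH at C1, C2, C6, C9, C12; 5β-O-isovaleryl)
Conditions: HF·pyridine, pyridine, THF, 0 °C → rt
Reagents that add atoms: none
Why: Fluoride-driven desilylation under weakly acidic buffering removes all four TES groups without base-induced acyl migration from O5 to O6 and without ionising the Z-allylic carbinol.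

Step 19
Reactants: 30 pentaol isovalerate
Product: 33 target CNP0186412.2, via methylene lactol 31 (not isolated), via C2-carbinol lactone 32 (not isolated)
Conditions: activated MnO2 (excess), CH2Cl2, rt
Reagents that add atoms: none
Why: MnO2 allylic oxidation takes the primary allylic alcohol through the enal, its lactol with the cis 6α-OH and on to the α-methylene-γ-lactone, and converts the Z-allylic C2 carbinol into the Z-enone, while the saturated 9β-OH and the tertiary 1α-OH are not substrates.

Compound list
1 | methylglyoxal 1,1-dimethyl acetal | CC(=O)C(OC)OC | starting material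
2 | naphthalen-2-ylmethanol | OCc1ccc2ccccc2c1 | starting material
3 | 1,1-bis(naphthalen-2-ylmethoxy)propan-2-one | CC(=O)C(OCc1ccc2ccccc2c1)OCc1ccc2ccccc2c1 | intermediate
4 | 3,3-bis(naphthalen-2-ylmethoxy)-2-(triethylsilyloxy)prop-1-ene | C=C(O[Si](CC)(CC)CC)C(OCc1ccc2ccccc2c1)OCc1ccc2ccccc2c1 | intermediate
5 | furan | c1ccoc1 | starting material
6 | 1-(naphthalen-2-ylmethoxy)-2-(triethylsilyloxy)allyl cation (triflate ion pair bound to the squaramide) | C=C(O[Si](CC)(CC)CC)C=[O+]Cc1ccc2ccccc2c1 | intermediate
7 | (1R,2S,5R)-2-(naphthalen-2-ylmethoxy)-8-oxabicyclo[3.2.1]oct-6-en-3-one; C1 ketone, equatorial 5β-ONAP, 6α,9α-bridge | O1[C@@H]2C=C[C@H]1CC(=O)[C@H]2OCc3ccc4ccccc4c3 | intermediate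
8 | C1(C10)-enol triflate of 7 | O1[C@@H]2C=C[C@H]1C=C(OS(=O)(=O)C(F)(F)F)[C@H]2OCc3ccc4ccccc4c3 | intermediate
9 | methyl C1-carboxylate, C1=C10 | O1[C@@H]2C=C[C@H]1C=C(C(=O)OC)[C@H]2OCc3ccc4ccccc4c3 | intermediate
10 | methyl trimethylsilyl ketene acetal, 10α-methyl | O1[C@@H]2C=C[C@H]1[C@H](C)C(=C(OC)O[Si](C)(C)C)[C@H]2OCc3ccc4ccccc4c3 | intermediate
11 | 1α-trimethylsilyloxy methyl ester | O1[C@@H]2C=C[C@H]1[C@H](C)[C@@](O[Si](C)(C)C)(C(=O)OC)[C@H]2OCc3ccc4ccccc4c3 | intermediate
12 | 1α-hydroxy-10α-methyl methyl ester (1β-CO2Me) | O1[C@@H]2C=C[C@H]1[C@H](C)[C@@](O)(C(=O)OC)[C@H]2OCc3ccc4ccccc4c3 | intermediate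
13 | bicyclic diol (1α-OH, 1β-CH2OH) | O1[C@@H]2C=C[C@H]1[C@H](C)[C@@](O)(CO)[C@H]2OCc3ccc4ccccc4c3 | intermediate
14 | 2-bromopropene | CC(Br)=C | starting material
15 | isopropenyllithium | [Li]C(C)=C | intermediate
16 | ring-opened triol (6α-OH, 7α-isopropenyl, C8=C9) | O[C@@H]1[C@H](C(C)=C)C=C[C@H](C)[C@@](O)(CO)[C@H]1OCc2ccc3ccccc3c2 | intermediate
17 | α-hydroxy aldehyde | O[C@@H]1[C@H](C(C)=C)C=C[C@H](C)[C@@](O)(C=O)[C@H]1OCc2ccc3ccccc3c2 | intermediate
18 | α-hydroxy acid | O[C@@H]1[C@H](C(C)=C)C=C[C@H](C)[C@@](O)(C(=O)O)[C@H]1OCc2ccc3ccccc3c2 | intermediate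
19 | iodolactone (9β-O lactone, 8α-iodide) | I[C@@H]1[C@@H]2[C@H](C)[C@@](O)(C(=O)O2)[C@@H](OCc3ccc4ccccc4c3)[C@H](O)[C@@H]1C(C)=C | intermediate
20 | C2/C9 γ-lactone, C8 = CH2 | O[C@@H]1[C@H](C(C)=C)C[C@@H]2[C@H](C)[C@@](O)(C(=O)O2)[C@H]1OCc3ccc4ccccc4c3 | intermediate
21 | lactone with 7α-(3-hydroxyprop-1-en-2-yl) arm | O[C@@H]1[C@H](C(=C)CO)C[C@@H]2[C@H](C)[C@@](O)(C(=O)O2)[C@H]1OCc3ccc4ccccc4c3 | intermediate
22 | bridged lactol | O[C@@H]1[C@H](C(=C)CO)C[C@@H]2[C@H](C)[C@@](O)(C(O)O2)[C@H]1OCc3ccc4ccccc4c3 | intermediate
23 | (Z)-1-bromoprop-1-ene | Br/C=C\C | starting material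
24 | (Z)-prop-1-enyllithium | [Li]/C=C\C | intermediate
25 | pentaol NAP ether with (Z)-1-hydroxybut-2-enyl chain | O[C@@H]1[C@H](C(=C)CO)C[C@@H](O)[C@H](C)[C@@](O)(C(O)/C=C\C)[C@H]1OCc2ccc3ccccc3c2 | intermediate
26 | tetrakis-TES ether | CC[Si](CC)(CC)O[C@@H]1[C@H](C(=C)CO[Si](CC)(CC)CC)C[C@@H](O[Si](CC)(CC)CC)[C@H](C)[C@@](O)(C(O[Si](CC)(CC)CC)/C=C\C)[C@H]1OCc2ccc3ccccc3c2 | intermediate
27 | 5β-alcohol | CC[Si](CC)(CC)O[C@@H]1[C@H](C(=C)CO[Si](CC)(CC)CC)C[C@@H](O[Si](CC)(CC)CC)[C@H](C)[C@@](O)(C(O[Si](CC)(CC)CC)/C=C\C)[C@H]1O | intermediate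
28 | 3-methylbutanoic anhydride | CC(C)CC(=O)OC(=O)CC(C)C | starting material
29 | 5β-isovalerate, tetrakis-TES | CC[Si](CC)(CC)O[C@@H]1[C@H](C(=C)CO[Si](CC)(CC)CC)C[C@@H](O[Si](CC)(CC)CC)[C@H](C)[C@@](O)(C(O[Si](CC)(CC)CC)/C=C\C)[C@H]1OC(=O)CC(C)C | intermediate
30 | pentaol isovalerate | O[C@@H]1[C@H](C(=C)CO)C[C@@H](O)[C@H](C)[C@@](O)(C(O)/C=C\C)[C@H]1OC(=O)CC(C)C | intermediate
31 | cis-fused α-methylene lactol | C=C1C(O)O[C@@H]2[C@H]1C[C@@H](O)[C@H](C)[C@@](O)(C(O)/C=C\C)[C@H]2OC(=O)CC(C)C | intermediate
32 | α-methylene lactone with C2 carbinol | C=C1C(=O)O[C@@H]2[C@H]1C[C@@H](O)[C@H](C)[C@@](O)(C(O)/C=C\C)[C@H]2OC(=O)CC(C)C | intermediate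
33 | CNP0186412.2 | C=C1C(=O)O[C@@H]2[C@H]1C[C@@H](O)[C@H](C)[C@@](O)(C(=O)/C=C\C)[C@H]2OC(=O)CC(C)C | target

Total step count: 19. Longest linear sequence: 19 steps (1 → 33); 2, 5, 14, 23 and 28 enter as purchased.

Steps most likely to fail

1. Step 8. The bicycle is nearly mirror-symmetric around the alkene, so discrimination between C7 and C8 may be poor; attack at C8 would break the C6-O bond instead. In addition, the sp2 organolithium may add slowly and may metalate the naphthylmethyl CH2.
Fallback (catalyst control in place of substrate control): 13 is converted with 2,2-dimethoxypropane and PPTS into the spiro-acetonide F1. F1 is opened with diisopropenylzinc, PdCl2(MeCN)2 and one enantiomer of Tol-BINAP. This catalyst type desymmetrises meso 8-oxabicyclo[3.2.1]octenes by exo carbopalladation and β-oxygen elimination, so its choice between enantiotopic carbons becomes here a choice between C7 and C8. The product is the ring-opened acetonide F2, and 80% AcOH releases 16, where the route is rejoined.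

2. Step 3. Exchange of benzyl for naphthylmethyl may erode enantioface or compact-mode control. The cation may lose the arylmethyl group early, or furan may be intercepted after the first bond only.
Fallback (resolution in place of asymmetric catalysis): 4 and 5 are combined with catalytic Me3SiOTf alone in CH2Cl2 at −78 °C. This achiral variant reliably gives the equatorial ether as the racemate of 7 with its antipode ent-7 F3. The two are separated by preparative chromatography on a chiral stationary phase, and the route is rejoined at 7.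

3. Step 19. The hindered C2 carbinol may oxidise slowly, the C1/C2 glycol may be cleaved, or the Z double bond may isomerise on the oxide surface during the long contact time.
Fallback (enone made directly from the lactone, so that the last oxidation acts on the primary alcohol alone):
- 21 is silylated (Et3SiCl, imidazole) to the bis-TES lactone F4.
- One equivalent of 24 beyond that consumed by the free C1-OH is added at −78 °C. It adds once to the lactone carbonyl, because the lithium lactolate persists until the quench, and gives the Z-enone F5 with free 9β-OH.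
- Et3SiCl gives the tris-TES enone F6, and DDQ gives the 5β-alcohol F7.
- Isovaleryl chloride in pyridine, without a nucleophilic catalyst, gives the isovalerate F8, and HF·pyridine gives the enone triol F9.
- TEMPO/PhI(OAc)2, selective for the primary allylic alcohol, passes through the enone lactol F10 and arrives at 33.

Further compounds
F1 | step 8 | spiro-acetonide of 13 | O1[C@@H]2C=C[C@H]1[C@H](C)[C@@](O3)(COC3(C)C)[C@H]2OCc4ccc5ccccc5c4
F2 | step 8 | acetonide of 16 | O[C@@H]1[C@H](C(C)=C)C=C[C@H](C)[C@@](O2)(COC2(C)C)[C@H]1OCc3ccc4ccccc4c3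
F3 | step 3 | ent-7, (1S,2R,5S)-2-(naphthalen-2-ylmethoxy)-8-oxabicyclo[3.2.1]oct-6-en-3-one | O1[C@H]2C=C[C@@H]1CC(=O)[C@@H]2OCc3ccc4ccccc4c3
F4 | step 19 | bis-TES ether of 21 | CC[Si](CC)(CC)O[C@@H]1[C@H](C(=C)CO[Si](CC)(CC)CC)C[C@@H]2[C@H](C)[C@@](O)(C(=O)O2)[C@H]1OCc3ccc4ccccc4c3
F5 | step 19 | Z-enone with free 9β-OH | CC[Si](CC)(CC)O[C@@H]1[C@H](C(=C)CO[Si](CC)(CC)CC)C[C@@H](O)[C@H](C)[C@@](O)(C(=O)/C=C\C)[C@H]1OCc2ccc3ccccc3c2
F6 | step 19 | tris-TES Z-enone | CC[Si](CC)(CC)O[C@@H]1[C@H](C(=C)CO[Si](CC)(CC)CC)C[C@@H](O[Si](CC)(CC)CC)[C@H](C)[C@@](O)(C(=O)/C=C\C)[C@H]1OCc2ccc3ccccc3c2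
F7 | step 19 | tris-TES Z-enone 5β-alcohol | CC[Si](CC)(CC)O[C@@H]1[C@H](C(=C)CO[Si](CC)(CC)CC)C[C@@H](O[Si](CC)(CC)CC)[C@H](C)[C@@](O)(C(=O)/C=C\C)[C@H]1O
F8 | step 19 | tris-TES Z-enone 5β-isovalerate | CC[Si](CC)(CC)O[C@@H]1[C@H](C(=C)CO[Si](CC)(CC)CC)C[C@@H](O[Si](CC)(CC)CC)[C@H](C)[C@@](O)(C(=O)/C=C\C)[C@H]1OC(=O)CC(C)C
F9 | step 19 | Z-enone triol isovalerate | O[C@@H]1[C@H](C(=C)CO)C[C@@H](O)[C@H](C)[C@@](O)(C(=O)/C=C\C)[C@H]1OC(=O)CC(C)C
F10 | step 19 | Z-enone α-methylene lactol | C=C1C(O)O[C@@H]2[C@H]1C[C@@H](O)[C@H](C)[C@@](O)(C(=O)/C=C\C)[C@H]2OC(=O)CC(C)C
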